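- Late in Monday's run target stands still with substrate in the flask: 20.3% target beside 78.3% substrate at 15.0 min, against 20.5% at 10.0 min, so do not extend this recipe for yield.

| flask | substrate | coupling partner | catalyst | remark | time |
|---|---|---|---|---|---|
| Monday's | 0.10 M | 0.40 M | 0.26 mM | run made earlier |  |
| Saturday's | 0.050 M | 0.40 M | 0.26 mM | run made earlier |  |
| Thursday's | 0.20 M | 0.40 M | 0.26 mM | run made earlier |  |
| eta | 0.10 M | 0.400 M | 0.26 mM | everything together at the start | 25 min |
| beta | 0.10 M (fed, over 10 min) | 0.400 M | 0.26 mM | all else is in the flask from the start; the feed brings no volume worth counting | 25 min |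
| epsilon | 0.10 M | 0.400 M (in portions, 3, over 10 min) | 0.26 mM | first portion at the start, last at 10 min | 25 min |
| alpha | 0.10 M | 0.400 M (fed, over 10 min) | 0.26 mM | all else is in the flask from the start; the feed brings no volume worth counting | 25 min |

| run | time / min | target / % | substrate / % |
|---|---|---|---|
| Monday's | 1.33 | 14.6 | 84.5 |
| Monday's | 2.00 | 16.9 | 82.0 |
| Monday's | 3.00 | 18.8 | 80.3 |
| Monday's | 4.00 | 19.2 | 79.4 |
| Monday's | 6.00 | 19.9 | 79.1 |
| Monday's | 10.0 | 20.5 | 78.7 |
| Monday's | 15.0 | 20.3 | 78.3 |
| Saturday's | 1.00 | 17.0 | 82.2 |
| Saturday's | 3.00 | 24.5 | 74.3 |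
| Saturday's | 6.00 | 25.9 | 72.0 |
| Saturday's | 8.00 | 25.9 | 72.0 |
| Saturday's | 12.0 | 25.7 | 71.9 |
| Saturday's | 15.0 | 26.2 | 72.4 |
| Saturday's | 20.0 | 25.8 | 72.4 |
| Thursday's | 1.00 | 8.6 | 91.1 |
| Thursday's | 3.00 | 12.8 | 86.7 |
| Thursday's | 6.00 | 13.4 | 85.4 |
| Thursday's | 8.00 | 13.9 | 85.6 |
| Thursday's | 12.0 | 13.6 | 85.3 |
| Thursday's | 15.0 | 13.3 | 85.3 |
| Thursday's | 20.0 | 13.6 | 85.6 |

(each reading ± 0.3 percentage points)



- the best flask by amount of target, in percent of the substrate charged; "all alike" if 1.5 percentage points covers them all (eta / beta / epsilon / alpha / all alike)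
- amount of target at the end, in percent of the substrate charged, eta
- amount of target at the end, in percent of the substrate charged, beta
- amount of target at the end, in percent of the substrate charged, epsilon
- amount of target at the end, in percent of the substrate charged, alpha

- Read the stall time, the time constant of the approach to the plateau: 1.05 min on Monday's first reading, 0.930 min on Saturday's.
- Read K, the crossing c(substrate) at which the rate stops following substrate (saturation): 0.0939 M from the Saturday and Thursday plateaus.
- Reckon the shot 0.0409 M from Saturday's: c(substrate) charged times the fraction turned to target, plus K times the natural log of charged over unturned substrate.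
- Check it on Monday's plateau, which went into neither K nor the shot: it gives 0.0416 M, so expect 20.3% from eta, which repeats Monday's recipe.
- Expect little from beta: one stall time of feed brings 0.01047 M, far below K, so the rate follows substrate and my reckoning of shot times that amount over K gives 4.56%.
- Give epsilon and alpha no figure from the shot: Monday's, Saturday's and Thursday's runs each hold coupling partner at 0.40 M, and these flasks dose it.
- The forecast named eta best, with 20.3% for eta, 3.5% for beta (below my figure), 9% for epsilon and 3.5% for alpha, noting: “Partner was never varied, so its order is unknown”.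
- The flasks give eta as best: eta 20.0%, beta 4.12%, epsilon 13.7%, alpha 11.7%.

    substrate + coupling partner + catalyst → target + catalyst, rate k1*[substrate]*[coupling partner]*[catalyst]/(1 + ([substrate]/sat1)) (0.0936 M, k = 74.6 M⁻² s⁻¹)
    coupling partner + catalyst + target → catalyst + over-reaction product (k = 22.6 M⁻² s⁻¹)
    coupling partner → decomposed reagent (k = 0.0100 s⁻¹)
    catalyst ⇌ dormant form (K = 2.43, k = 0.00742 s⁻¹)

- At 1.10 min in eta, coupling partner goes to decomposed reagent 18 times as fast as to target. At 25.0 min eta holds 0% of its charge of coupling partner, the limiting reagent, beside 78.5% of its substrate. The shot put beta at 4.56% against 4.12%. For eta's neighbour with 0.40 M substrate, take the log as the fraction itself: the shot over c(substrate) plus K gives 8.28%. The computed flask gives 8.06%.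

(The numbers in the tables were generated by integration on assumed constants; the scatter is artificial.)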